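## Analysis of the target

The target is the 3-O-[(2R)-2-methylbutanoyl] ester of (2R,3R)-pinobanksin: a chroman-4-one (benzo ring A fused to pyranone ring C) with a phenyl group (ring B) at C2, an acyloxy group at C3 and free hydroxyls at C5 and C7, the C5 hydroxyl being hydrogen-bonded to the C4 carbonyl. There are three stereocentres: C2 and C3 in ring C, trans to each other with both substituents equatorial, and the α-carbon of the side-chain acid. C3 is α to the ketone and epimerisable, so its configuration is thermodynamically slaved to C2 (trans favoured); C2 is the only centre of the core that needs an outside chiral influence. C2 is also benzylic, bonded to O1 and β to the ketone, so any free C3 enolate can expel the ring A phenoxide (E1cB, retro-oxa-Michael), which opens ring C and erases C2. The C2–C3 bond is easily dehydrogenated to the flavonol, and the ester joins a hindered secondary alcohol to an α-branched, epimerisable acid and must survive the unmasking of two phenols. The feature used by the strategy is the C2–C1' bond: ring B is an unsubstituted phenyl group on the C2 stereocentre, and without it rings A and C form a flat, achiral chromone whose C2 is the electrophilic β-carbon of a vinylogous ester. The difficulty is therefore control, not size: one absolute stereocentre on a base-labile ring, a second relayed from it, and a third in an acyl group that must be attached without epimerisation.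

## Retrosynthetic reasoning

**12 to 11.** The O5–H and O7–H groups are masked as benzyl ethers. Benzyl is chosen because it survives Lewis acid, peroxide oxidation and acylation, and leaves by hydrogenolysis under neutral conditions that enolise neither C3 nor the acyl α-carbon. The forward step must cleave two aryl benzyl ethers and leave the ester, the ketone and the C2–O1 bond.

**11 to 9 and 10.** The acyl C–O3 ester bond is cut. The side chain is available as the single enantiomer 10, and attaching it late keeps its α-centre away from all enolising steps. The forward reaction must acylate the hindered C3 hydroxyl of 9 without a ketene path and without a free C3 enolate.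

**9 to 6.** The C3–O bond is cut. C3 is α to the C4 ketone, so the oxygen can come from oxidation of the silyl enol ether 7 through epoxide 8 (Rubottom oxidation). The C2 phenyl group directs the oxidant to the opposite face, so C3 needs no reagent control. The forward sequence must reach the enol ether without ever forming a free enolate.

**6 to 4 and 5 (key disconnection).** The C2–C1' bond is cut. This one cut removes ring B and the only catalyst-controlled stereocentre, and leaves the flat, achiral chromone 4. The forward reaction is an enantioselective 1,4-addition of the phenyl group of 5 to C2. The C3 oxygen is deliberately kept off the acceptor, because an α-substituent on the enone would block the insertion step. The usual route to this ring system never cuts this bond; it carries ring B in from the start and closes ring C around it.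

**4 to 1 and 2.** The O1–C2 and C2–C3 bonds are cut. C2 is a one-carbon unit supplied by 2, which condenses with the methyl ketone of 1 to the enaminone 3 and is then closed onto the phenol. 1 already holds ring A with both benzyl ethers in place.

## Alternatives that were turned down

**Alternative 1:** (the textbook route) Disconnection: O1–C2 of ring C, with the C3 oxygen and both stereocentres taken from a chalcone epoxide. Forward key step: acid removes the O-2' protecting group of epoxy ketone A1, and the freed ring A phenol attacks the benzylic epoxide carbon 6-endo with inversion to give 9. A1 would come from 1 by protection, Claisen–Schmidt condensation and asymmetric nucleophilic epoxidation. Turned down for these reasons: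
- Both ortho positions of the aroyl group are substituted in this series, so the aryl ketone is twisted out of the enone plane; nucleophilic asymmetric epoxidation should lose rate and face discrimination.
- O-2' needs a protecting group orthogonal to the benzyl ethers, which adds a step (six in all).
- The ring closure must win over 5-exo attack at the α-carbon and over SN1 leakage at the benzylic carbon.
- The precursor of the key step already holds every atom and both stereocentres, so nothing is simplified.

**Alternative 2:** Disconnection: C4–C4a, the aryl–acyl bond. Forward key step: intramolecular Friedel–Crafts acylation of acid A2 (activated as a mixed anhydride) onto ring A, which would give 11 directly. The cut is attractive because O1 is flanked by two equivalent, doubly activated ortho positions, and because the anti arrangement of O1 and O3 maps onto the inverting opening of a trans epoxy ester by the ring A phenol. Turned down for these reasons: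
- The phenoxide of a phloroglucinol ether is ambident (C- versus O-alkylation).
- The β-aryloxy ester on the way to A2 can lose the aryloxide by E1cB under the basic opening and saponification.
- In the acidic ring closure the benzylic C–O bond carries a very electron-rich aryloxy leaving group and can ionise, which would scramble the future C2.
- An ester exchange is needed before cyclisation, giving at least six steps, and the precursor is as complex as the product.

**Alternative 3:** Disconnection: C3–C4, a union of two carbonyl carbons of like polarity by umpolung. Forward key step: intramolecular crossed benzoin reaction of dialdehyde A3 under a chiral N-heterocyclic carbene. The acyl anion equivalent formed at the aromatic aldehyde adds to the aliphatic aldehyde and closes ring C to 9, while the α-aryloxy-α-phenyl aldehyde centre (the future C2) racemises through its enol, so the step would be a dynamic kinetic resolution. Turned down for these reasons: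
- The aromatic aldehyde sits between two ortho oxygens on a strongly donating ring, so it forms the Breslow intermediate slowly; the carbene should attack the aliphatic aldehyde instead and give the regioisomeric 4-hydroxy-3-ketone.
- The α-ketol product stays in a basic medium in which retro-benzoin and E1cB opening of ring C are open.
- A3 needs two aldehydes unveiled one after the other, which costs more steps than the key step saves.

Key step: step 2

Remark on the chemistry: 1 and 10 are taken to be purchasable as such, and the sense of asymmetric induction in step 2 is assigned by analogy with the behaviour of the same ligand class on cyclic enones.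

## Route

Step 1
Reactants: 1 1-[2,4-bis(benzyloxy)-6-hydroxyphenyl]ethan-1-one; 2 N,N-dimethylformamide dimethyl acetal
Product: 4 5,7-bis(benzyloxy)-4H-chromen-4-one, via enaminone 3 (not isolated)
Conditions: 2 (3 equiv), toluene, 100 °C; then conc. aq. HCl, CH2Cl2, 40 °C
Reagents that add atoms: none
Why: Condensation of the methyl ketone of 1 with the amide acetal 2 gives the (E)-enaminone 3; acid then triggers 6-endo addition of the hydrogen-bonded phenol to the enaminone β-carbon and loss of dimethylamine (enaminone route to chromones), and aryl benzyl ethers withstand this brief acid treatment.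

Step 2
Reactants: 4 5,7-bis(benzyloxy)-4H-chromen-4-one; 5 phenylboronic acid
Product: 6 (2S)-5,7-bis(benzyloxy)-2-phenyl-2,3-dihydro-4H-chromen-4-one
Conditions: 5 (2 equiv), Pd(OCOCF3)2 (5 mol %), (R)-4-tert-butyl-2-(pyridin-2-yl)-4,5-dihydrooxazole [(R)-t-BuPyOX] (6 mol %), NH4PF6 (30 mol %), H2O (5 equiv), ClCH2CH2Cl, 60 °C
Reagents that add atoms: none
Why: Asymmetric conjugate arylation of the Hayashi–Miyaura type, run with a cationic divalent palladium–pyridine-oxazoline catalyst, a reaction type established for chromones and arylboronic acids. Transmetalation of 5 gives a phenylpalladium species that coordinates the C2=C3 bond of 4 and inserts it syn, phenyl going to C2 and palladium to C3; the C-bound enolate tautomerises to the O-bound form and is protonated by water, which returns the catalyst without a change of oxidation state. No ring is closed: the step forms the C2–C1' bond and completes the carbon skeleton. The only new stereocentre is C2, set in the insertion by the tert-butyl group of the ligand, which blocks one quadrant at palladium; the (R) ligand is chosen because, by analogy with the facial sense of its antipode on cyclic enones, it should place phenyl on the Re face of C2 and give (2S). Three selectivities are needed: 1,4- over 1,2-addition, which is inherent in the insertion mechanism; protonation instead of β-hydride elimination to the flavone, secured because the only β-hydrogen (at C2) is anti to palladium after syn insertion in the ring; and survival of C2 in the product, secured by the absence of base, so that ring C cannot open by an E1cB path. The electron-rich ring A lowers the electrophilicity of C2, which is why a cationic catalyst, excess 5 and 60 °C are planned.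

Step 3
Reactants: 6 (2S)-5,7-bis(benzyloxy)-2-phenyl-2,3-dihydro-4H-chromen-4-one
Product: 9 (2R,3R)-5,7-bis(benzyloxy)-3-hydroxy-2-phenyl-2,3-dihydro-4H-chromen-4-one, via silyl enol ether 7 (not isolated), via silyloxy epoxide 8 (not isolated)
Conditions: a) TMSOTf, Et3N, CH2Cl2, 0 °C; b) solvent exchange, dimethyldioxirane in acetone, −40 °C to 0 °C; c) aq. citric acid, THF, rt
Reagents that add atoms: dimethyldioxirane, CC1(C)OO1
Why: Soft enolisation (silyl triflate and amine) gives enol ether 7 without a free enolate, so the E1cB opening of ring C that would erase C2 is avoided; in the Rubottom oxidation dimethyldioxirane epoxidises C3=C4 on the face anti to the C2 phenyl group, and acidic collapse of 8 leaves the new C3–O bond trans to phenyl, which is (3R). A cis epimer, if formed, should drain into the diequatorial trans ketol by acid-catalysed enolisation at C3.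

Step 4
Reactants: 9 (2R,3R)-5,7-bis(benzyloxy)-3-hydroxy-2-phenyl-2,3-dihydro-4H-chromen-4-one; 10 (2R)-2-methylbutanoic acid
Product: 11 (2R,3R)-5,7-bis(benzyloxy)-4-oxo-2-phenyl-3,4-dihydro-2H-chromen-3-yl (2R)-2-methylbutanoate
Conditions: 10 (1.5 equiv), DCC, DMAP (0.2 equiv), CH2Cl2, 0 °C to rt
Reagents that add atoms: none
Why: Steglich esterification: the carbodiimide activates 10 and DMAP transfers the acyl group to the hindered, hydrogen-bonded C3 hydroxyl; with catalytic DMAP at low temperature and no acid chloride or stoichiometric amine base there is no ketene path that could epimerise the α-carbon of the acyl group, and C2 and C3 are not enolised.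

Step 5
Reactants: 11 (2R,3R)-5,7-bis(benzyloxy)-4-oxo-2-phenyl-3,4-dihydro-2H-chromen-3-yl (2R)-2-methylbutanoate
Product: 12 (2R,3R)-5,7-dihydroxy-4-oxo-2-phenyl-3,4-dihydro-2H-chromen-3-yl (2R)-2-methylbutanoate
Conditions: H2 (1 atm), 10% Pd/C, EtOAc, rt
Reagents that add atoms: none
Why: Hydrogenolysis of the two aryl benzyl ethers over zerovalent palladium on carbon at 1 atm leaves the ester and the aryl ketone; the C2–O1 bond is benzylic too, but it is secondary and ring-bound and should remain if the reaction is stopped after two equivalents of H2 in a non-acidic solvent.

## Compound list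

1 | 1-[2,4-bis(benzyloxy)-6-hydroxyphenyl]ethan-1-one | CC(=O)c1c(O)cc(OCc2ccccc2)cc1OCc1ccccc1 | starting material
2 | N,N-dimethylformamide dimethyl acetal | COC(OC)N(C)C | starting material
3 | (E)-1-[2,4-bis(benzyloxy)-6-hydroxyphenyl]-3-(dimethylamino)prop-2-en-1-one | CN(C)/C=C/C(=O)c1c(O)cc(OCc2ccccc2)cc1OCc1ccccc1 | intermediate
4 | 5,7-bis(benzyloxy)-4H-chromen-4-one | O=c1ccoc2cc(OCc3ccccc3)cc(OCc3ccccc3)c12 | intermediate
5 | phenylboronic acid | OB(O)c1ccccc1 | starting material
6 | (2S)-5,7-bis(benzyloxy)-2-phenyl-2,3-dihydro-4H-chromen-4-one | O=C1C[C@@H](c2ccccc2)Oc2cc(OCc3ccccc3)cc(OCc3ccccc3)c12 | intermediate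
7 | (2S)-5,7-bis(benzyloxy)-2-phenyl-4-[(trimethylsilyl)oxy]-2H-chromene | C[Si](C)(C)OC1=C[C@@H](c2ccccc2)Oc2cc(OCc3ccccc3)cc(OCc3ccccc3)c12 | intermediate
8 | (2R,3R,4R)-5,7-bis(benzyloxy)-3,4-epoxy-2-phenyl-4-[(trimethylsilyl)oxy]-3,4-dihydro-2H-chromene (epoxide oxygen anti to the 2-phenyl group) | C[Si](C)(C)O[C@@]12O[C@@H]1[C@@H](c1ccccc1)Oc1cc(OCc3ccccc3)cc(OCc3ccccc3)c12 | intermediate
9 | (2R,3R)-5,7-bis(benzyloxy)-3-hydroxy-2-phenyl-2,3-dihydro-4H-chromen-4-one | O[C@H]1C(=O)c2c(OCc3ccccc3)cc(OCc3ccccc3)cc2O[C@@H]1c1ccccc1 | intermediate
10 | (2R)-2-methylbutanoic acid | CC[C@@H](C)C(=O)O | starting material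
11 | (2R,3R)-5,7-bis(benzyloxy)-4-oxo-2-phenyl-3,4-dihydro-2H-chromen-3-yl (2R)-2-methylbutanoate | CC[C@@H](C)C(=O)O[C@H]1C(=O)c2c(OCc3ccccc3)cc(OCc3ccccc3)cc2O[C@@H]1c1ccccc1 | intermediate
12 | (2R,3R)-5,7-dihydroxy-4-oxo-2-phenyl-3,4-dihydro-2H-chromen-3-yl (2R)-2-methylbutanoate | CC[C@@H](C)C(=O)O[C@H]1C(=O)c2c(O)cc(O)cc2O[C@@H]1c1ccccc1 | target

## Step count and least certain steps

Total step count: 5. Longest linear sequence: 5 steps (1 to 4 to 6 to 9 to 11 to 12).

**Step 2 (key step).** Most likely to go wrong:
- slow insertion into the donor-rich vinylogous ester, so that protodeboronation and homocoupling of 5 consume the aryl donor;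
- erosion of enantiopurity by reversible opening of ring C at 60 °C;
- a lower level or the opposite sense of induction than the enone analogy predicts.

The nearest change of conditions is a monovalent rhodium catalyst with an electron-poor atropisomeric bisphosphine, or the antipodal ligand if only the sense is wrong. The fallback changes the approach: it sets out from 1 and comes back at 6. Claisen–Schmidt condensation of 1 with benzaldehyde (KOH, EtOH) gives (E)-1-[2,4-bis(benzyloxy)-6-hydroxyphenyl]-3-phenylprop-2-en-1-one F1. NaOAc in boiling EtOH closes ring C by oxa-Michael addition to racemic 5,7-bis(benzyloxy)-2-phenyl-2,3-dihydro-4H-chromen-4-one F2. The enantiomers are separated on a chiral stationary phase; the (2S) enantiomer is 6, and the (2R) enantiomer is returned with base to the F1/F2 equilibrium and resolved again, so the material is funnelled to one enantiomer over several cycles.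

**Step 3.** Most likely to go wrong:
- loss of the C2 configuration if ring C opens before silylation is complete;
- attack of the oxidant on the phenyl-bearing face, giving the cis ketol;
- over-oxidation of the free α-ketol to the flavonol during work-up.

The fallback sets out from 1 and comes back at 9, bypassing the flavanone stage. Protection of O-2' (NaH, MOMCl, DMF) gives 1-[2,4-bis(benzyloxy)-6-(methoxymethoxy)phenyl]ethan-1-one F3. Claisen–Schmidt condensation with benzaldehyde (KOH, EtOH) gives (E)-1-[2,4-bis(benzyloxy)-6-(methoxymethoxy)phenyl]-3-phenylprop-2-en-1-one F4. Juliá–Colonna epoxidation (poly-L-leucine, urea–H2O2, DBU, THF) should give [(2R,3S)-3-phenyloxiran-2-yl][2,4-bis(benzyloxy)-6-(methoxymethoxy)phenyl]methanone F5 (the compound called A1 above). HCl in MeOH then removes the MOM group, and the freed phenol opens the epoxide 6-endo at the benzylic carbon with inversion to give 9. The twist of the aroyl group is expected to cost selectivity in the epoxidation, which is why this is the fallback and not the route.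

**Step 4.** Most likely to go wrong:
- sluggish acyl transfer to the hindered hydroxyl, with rearrangement of the activated acid to the N-acylurea;
- partial epimerisation at the α-carbon of the acyl group in the acylpyridinium stage;
- DMAP-induced enolisation at C3 followed by opening of ring C.

The fallback sets out from 6 (with 10) and comes back at 11 without acylating a carbinol. 10 and DCC (0.5 equiv) give (2R)-2-methylbutanoic anhydride F6. F6 and catalytic TsOH convert 6 into the enol ester (2S)-5,7-bis(benzyloxy)-2-phenyl-2H-chromen-4-yl (2R)-2-methylbutanoate F7. Dimethyldioxirane epoxidises F7 anti to phenyl to (2R,3R,4R)-5,7-bis(benzyloxy)-3,4-epoxy-2-phenyl-3,4-dihydro-2H-chromen-4-yl (2R)-2-methylbutanoate F8. Catalytic TsOH then induces the 1,2-acyloxy shift of the enol ester epoxide rearrangement, expected under protic acid to occur with retention at C3, and gives 11. Should inversion intervene, the cis ester would epimerise at C3 to the trans isomer 11.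

**Step 5.** Most likely to go wrong: hydrogenolysis going on to the benzylic C2–O1 bond (reductive opening of ring C), or reduction of the aryl ketone once the phenols are free. The fallback sets out from 11 and comes back at 12 with a different bond-breaking mode: BCl3 and pentamethylbenzene in CH2Cl2 at −78 °C cleave both aryl benzyl ethers by Lewis-acid-assisted heterolysis with capture of the benzyl cation, which cannot reduce the C2–O1 bond or the ketone and leaves the ester. No new compound arises on the way.

## Further compounds

F1 | step 2 | (E)-1-[2,4-bis(benzyloxy)-6-hydroxyphenyl]-3-phenylprop-2-en-1-one | O=C(/C=C/c1ccccc1)c1c(O)cc(OCc2ccccc2)cc1OCc1ccccc1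
F2 | step 2 | racemic 5,7-bis(benzyloxy)-2-phenyl-2,3-dihydro-4H-chromen-4-one | O=C1CC(c2ccccc2)Oc2cc(OCc3ccccc3)cc(OCc3ccccc3)c12
F3 | step 3 | 1-[2,4-bis(benzyloxy)-6-(methoxymethoxy)phenyl]ethan-1-one | CC(=O)c1c(OCOC)cc(OCc2ccccc2)cc1OCc1ccccc1
F4 | step 3 | (E)-1-[2,4-bis(benzyloxy)-6-(methoxymethoxy)phenyl]-3-phenylprop-2-en-1-one | O=C(/C=C/c1ccccc1)c1c(OCOC)cc(OCc2ccccc2)cc1OCc1ccccc1
F5 | step 3 | [(2R,3S)-3-phenyloxiran-2-yl][2,4-bis(benzyloxy)-6-(methoxymethoxy)phenyl]methanone | O=C(c1c(OCOC)cc(OCc2ccccc2)cc1OCc1ccccc1)[C@@H]1O[C@H]1c1ccccc1
F6 | step 4 | (2R)-2-methylbutanoic anhydride | CC[C@@H](C)C(=O)OC(=O)[C@H](C)CC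
F7 | step 4 | (2S)-5,7-bis(benzyloxy)-2-phenyl-2H-chromen-4-yl (2R)-2-methylbutanoate | CC[C@@H](C)C(=O)OC1=C[C@@H](c2ccccc2)Oc2cc(OCc3ccccc3)cc(OCc3ccccc3)c12
F8 | step 4 | (2R,3R,4R)-5,7-bis(benzyloxy)-3,4-epoxy-2-phenyl-3,4-dihydro-2H-chromen-4-yl (2R)-2-methylbutanoate (epoxide oxygen anti to the 2-phenyl group) | CC[C@@H](C)C(=O)O[C@@]12O[C@@H]1[C@@H](c1ccccc1)Oc1cc(OCc3ccccc3)cc(OCc3ccccc3)c12
F0 | step 5 | none | none
A1 | alternative 1 | [(2R,3S)-3-phenyloxiran-2-yl][2,4-bis(benzyloxy)-6-(methoxymethoxy)phenyl]methanone | O=C(c1c(OCOC)cc(OCc2ccccc2)cc1OCc1ccccc1)[C@@H]1O[C@H]1c1ccccc1
A2 | alternative 2 | (2R,3R)-3-[3,5-bis(benzyloxy)phenoxy]-2-{[(2R)-2-methylbutanoyl]oxy}-3-phenylpropanoic acid | CC[C@@H](C)C(=O)O[C@@H](C(=O)O)[C@H](Oc1cc(OCc2ccccc2)cc(OCc2ccccc2)c1)c1ccccc1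
A3 | alternative 3 | racemic 2,4-bis(benzyloxy)-6-(2-oxo-1-phenylethoxy)benzaldehyde | O=CC(Oc1cc(OCc2ccccc2)cc(OCc2ccccc2)c1C=O)c1ccccc1
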